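**Plan**
Malabaricone C is 1-(2,6-dihydroxyphenyl)-9-(3,4-dihydroxyphenyl)nonan-1-one. Ring A (C1'–C6') has three adjacent unsubstituted CH carbons (C3', C4', C5') and the acyl-bearing C1' lying between the two oxygenated carbons C2' and C6'. This is the pattern formed when vinylketene (C2'–C5') takes up a 1-alkoxyalkyne (C1', C6').
Retrosynthesis: the four aryl ethers and the C-1 ketone are unmasked last. Ring A is then cut at C1'–C2' and C5'–C6' into cyclobutenone and an ynol ether, the ynol ether at C1–C1' into ethoxyacetylene and 9-(3,4-dimethoxyphenyl)nonanal, and the chain at C9–aryl into veratrole and monomethyl azelate.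
Forward: the chain is joined to the catechol ring by Friedel–Crafts acylation, then to the alkyne by acetylide addition. Ring A, the only ring built, is made last by benzannulation, followed by desilylation, oxidation and ether cleavage.
Stereochemistry: the target has none.

Key step: step 8

Assumption: because the target is achiral, the carbinol carbon made in step 4 is carried as a racemate and is removed by the oxidation in step 10; compound 15 is a transient mixture of diastereomers.

**Route**

Step 1
Reactants: 1 azelaic acid monomethyl ester; 2 1,2-dimethoxybenzene (veratrole)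
Product: 4 methyl 9-(3,4-dimethoxyphenyl)-9-oxononanoate, via acid chloride 3 (not isolated)
Conditions: (COCl)2, cat. DMF, CH2Cl2, 0 °C to rt; then 2, AlCl3, CH2Cl2, 0 °C to rt; ice/aq. HCl
Reagents that add atoms: none
Why: Friedel–Crafts acylation, in which the acylium ion from the acid chloride made in the flask attacks veratrole para to one methoxy group (the least hindered activated position) while the methyl ester is inert to AlCl3 at this temperature.

Step 2
Reactants: 4 methyl 9-(3,4-dimethoxyphenyl)-9-oxononanoate
Product: 5 methyl 9-(3,4-dimethoxyphenyl)nonanoate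
Conditions: Et3SiH, CF3CO2H, rt
Reagents that add atoms: none
Why: Ionic hydrogenation, in which the protonated electron-rich aryl ketone is reduced by hydride transfer through the methoxy-stabilised benzylic cation down to the methylene, leaving the ester untouched.

Step 3
Reactants: 5 methyl 9-(3,4-dimethoxyphenyl)nonanoate
Product: 6 9-(3,4-dimethoxyphenyl)nonanal
Conditions: i-Bu2AlH, CH2Cl2, −78 °C; MeOH, then aq. potassium sodium tartrate
Reagents that add atoms: none
Why: Partial reduction of a methyl ester with i-Bu2AlH, where the tetrahedral aluminium hemiacetal persists at −78 °C and releases the aldehyde only on work-up.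

Step 4
Reactants: 6 9-(3,4-dimethoxyphenyl)nonanal; 7 ethoxyacetylene
Product: 9 11-(3,4-dimethoxyphenyl)-1-ethoxyundec-1-yn-3-ol (racemic), via lithium ethoxyacetylide 8 (not isolated)
Conditions: 7, n-BuLi, THF, −78 °C; then 6, −78 to −40 °C; H2O quench; chromatography on Et3N-deactivated silica
Reagents that add atoms: none
Why: 1,2-Addition of a lithium acetylide to an aldehyde, which should form the C1–C1' bond cleanly; the new carbinol centre arises as a racemate, which is acceptable because it becomes the ketone carbon in step 10.

Step 5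
Reactants: 9 11-(3,4-dimethoxyphenyl)-1-ethoxyundec-1-yn-3-ol (racemic)
Product: 10 tert-butyl{[11-(3,4-dimethoxyphenyl)-1-ethoxyundec-1-yn-3-yl]oxy}dimethylsilane (racemic)
Conditions: TBSCl, imidazole, DMF, rt
Reagents that add atoms: tert-butyldimethylsilyl chloride, CC(C)(C)[Si](C)(C)Cl
Why: Imidazole-promoted silylation of a secondary alcohol, run under basic conditions so that the acid-labile ynol ether cannot undergo Meyer–Schuster rearrangement.

Step 6
Reactants: 11 3-oxocyclobutane-1-carboxylic acid
Product: 12 3-bromocyclobutan-1-one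
Conditions: HgO, Br2, MgSO4, CH2Cl2, reflux, dark
Reagents that add atoms: bromine, BrBr
Why: Hunsdiecker bromodecarboxylation in its Cristol–Firth form, in which the acyl hypobromite fragments to a cyclobutyl radical that is trapped by bromine.

Step 7
Reactants: 12 3-bromocyclobutan-1-one
Product: 13 cyclobut-2-en-1-one
Conditions: n-Bu3N, neat, rt, reduced pressure, distillate collected at −78 °C and taken up in cold toluene
Reagents that add atoms: none
Why: E1cB dehydrobromination of a β-bromo ketone by a tertiary amine, the volatile enone being removed from the base as it forms so that it does not polymerise.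

Step 8
Reactants: 10 tert-butyl{[11-(3,4-dimethoxyphenyl)-1-ethoxyundec-1-yn-3-yl]oxy}dimethylsilane (racemic); 13 cyclobut-2-en-1-one
Product: 18 2-[1-(tert-butyldimethylsilyloxy)-9-(3,4-dimethoxyphenyl)nonyl]-3-ethoxyphenol (racemic), via vinylketene 14 (not isolated), via 4-vinylcyclobutenone 15 (not isolated), via dienylketene 16 (not isolated), via cyclohexadienone tautomer 17 (not isolated)
Conditions: 13 (2.5 equiv, added in portions as a cold toluene solution), toluene, 80 °C, sealed tube, Ar
Reagents that add atoms: none
Why: At 80 °C cyclobutenone 13 should open by four-electron electrocyclic cleavage to vinylketene 14, whose carbonyl carbon is attacked by the nucleophilic alkyne carbon remote from oxygen in 10, giving 15 by a [2+2] cycloaddition, and 15 in turn opens to dienylketene 16. Ring A then closes by thermal disrotatory six-electron electrocyclisation of 16 (ketene carbon to terminal vinyl carbon) to dienone 17, which tautomerises irreversibly to phenol 18, so that the two alkyne carbons are inserted through the new bonds C1'–C2' and C5'–C6'. The closest known reaction type is the Danheiser benzannulation of cyclobutenones with alkoxy- and siloxyalkynes to 2-substituted resorcinol monoethers. No stereocentre is created, since the racemic carbinol carbon is a spectator and the ring stereocentre of 15 is erased when that ring opens. The selectivity needed is the regiochemistry of the ketene–alkyne union, which the polarisation of the ynol ether secures and which places the chain carbon between the hydroxyl and ethoxy groups; C-1 is carried as a silyl ether so that the alkyne stays electron-rich. Keeping the bath at 80 °C holds 10 below the temperature at which ethoxyalkynes lose ethylene by retro-ene reaction, and the excess of 13 added in portions offsets self-condensation of 13 and 14.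

Step 9
Reactants: 18 2-[1-(tert-butyldimethylsilyloxy)-9-(3,4-dimethoxyphenyl)nonyl]-3-ethoxyphenol (racemic)
Product: 19 2-[9-(3,4-dimethoxyphenyl)-1-hydroxynonyl]-3-ethoxyphenol (racemic)
Conditions: Bu4NF, AcOH, THF, 0 °C to rt
Reagents that add atoms: none
Why: Fluoride-driven cleavage of a silyl ether, buffered with acetic acid so that neither phenoxide chemistry nor ionisation of the electron-rich benzylic carbinol should intervene.

Step 10
Reactants: 19 2-[9-(3,4-dimethoxyphenyl)-1-hydroxynonyl]-3-ethoxyphenol (racemic)
Product: 20 9-(3,4-dimethoxyphenyl)-1-(2-ethoxy-6-hydroxyphenyl)nonan-1-one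
Conditions: MnO2 (activated, excess), CH2Cl2, rt
Reagents that add atoms: none
Why: Selective oxidation of a benzylic alcohol on activated MnO2, which tolerates the free ortho phenol and gives a ketone stabilised by an internal hydrogen bond to it.

Step 11
Reactants: 20 9-(3,4-dimethoxyphenyl)-1-(2-ethoxy-6-hydroxyphenyl)nonan-1-one
Product: 21 malabaricone C, 1-(2,6-dihydroxyphenyl)-9-(3,4-dihydroxyphenyl)nonan-1-one
Conditions: BBr3 (excess), CH2Cl2, −78 °C to rt; then ice-water
Reagents that add atoms: none
Why: Lewis-acid cleavage of aryl alkyl ethers with BBr3 (bromide attacks the O-alkyl carbon of the boron-complexed ether), which should remove the two methyl ethers and the ethyl ether alike, the latter assisted by chelation to the ortho carbonyl.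

**Compound list**
1 | azelaic acid monomethyl ester (9-methoxy-9-oxononanoic acid) | COC(=O)CCCCCCCC(=O)O | starting material
2 | 1,2-dimethoxybenzene (veratrole) | COc1ccccc1OC | starting material
3 | methyl 9-chloro-9-oxononanoate | COC(=O)CCCCCCCC(=O)Cl | intermediate (not isolated)
4 | methyl 9-(3,4-dimethoxyphenyl)-9-oxononanoate | COC(=O)CCCCCCCC(=O)c1ccc(OC)c(OC)c1 | intermediate
5 | methyl 9-(3,4-dimethoxyphenyl)nonanoate | COC(=O)CCCCCCCCc1ccc(OC)c(OC)c1 | intermediate
6 | 9-(3,4-dimethoxyphenyl)nonanal | O=CCCCCCCCCc1ccc(OC)c(OC)c1 | intermediate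
7 | ethoxyacetylene (ethoxyethyne) | CCOC#C | starting material
8 | lithium ethoxyacetylide | CCOC#C[Li] | intermediate (not isolated)
9 | 11-(3,4-dimethoxyphenyl)-1-ethoxyundec-1-yn-3-ol (racemic) | CCOC#CC(O)CCCCCCCCc1ccc(OC)c(OC)c1 | intermediate
10 | tert-butyl{[11-(3,4-dimethoxyphenyl)-1-ethoxyundec-1-yn-3-yl]oxy}dimethylsilane (racemic) | CCOC#CC(O[Si](C)(C)C(C)(C)C)CCCCCCCCc1ccc(OC)c(OC)c1 | intermediate
11 | 3-oxocyclobutane-1-carboxylic acid | O=C1CC(C(=O)O)C1 | starting material
12 | 3-bromocyclobutan-1-one | O=C1CC(Br)C1 | intermediate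
13 | cyclobut-2-en-1-one | O=C1CC=C1 | intermediate
14 | buta-1,3-dien-1-one (vinylketene) | C=CC=C=O | intermediate (not isolated)
15 | 2-[1-(tert-butyldimethylsilyloxy)-9-(3,4-dimethoxyphenyl)nonyl]-4-ethenyl-3-ethoxycyclobut-2-en-1-one (racemic, diastereomer mixture) | C=CC1C(=O)C(C(O[Si](C)(C)C(C)(C)C)CCCCCCCCc2ccc(OC)c(OC)c2)=C1OCC | intermediate (not isolated)
16 | (3E)-2-[1-(tert-butyldimethylsilyloxy)-9-(3,4-dimethoxyphenyl)nonyl]-3-ethoxyhexa-1,3,5-trien-1-one (racemic; vinyl group cis to the ketene carbon) | C=C/C=C(/OCC)C(=C=O)C(O[Si](C)(C)C(C)(C)C)CCCCCCCCc1ccc(OC)c(OC)c1 | intermediate (not isolated)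
17 | 2-[1-(tert-butyldimethylsilyloxy)-9-(3,4-dimethoxyphenyl)nonyl]-3-ethoxycyclohexa-2,4-dien-1-one (racemic) | CCOC1=C(C(O[Si](C)(C)C(C)(C)C)CCCCCCCCc2ccc(OC)c(OC)c2)C(=O)CC=C1 | intermediate (not isolated)
18 | 2-[1-(tert-butyldimethylsilyloxy)-9-(3,4-dimethoxyphenyl)nonyl]-3-ethoxyphenol (racemic) | CCOc1cccc(O)c1C(O[Si](C)(C)C(C)(C)C)CCCCCCCCc1ccc(OC)c(OC)c1 | intermediate
19 | 2-[9-(3,4-dimethoxyphenyl)-1-hydroxynonyl]-3-ethoxyphenol (racemic) | CCOc1cccc(O)c1C(O)CCCCCCCCc1ccc(OC)c(OC)c1 | intermediate
20 | 9-(3,4-dimethoxyphenyl)-1-(2-ethoxy-6-hydroxyphenyl)nonan-1-one | CCOc1cccc(O)c1C(=O)CCCCCCCCc1ccc(OC)c(OC)c1 | intermediate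
21 | malabaricone C, 1-(2,6-dihydroxyphenyl)-9-(3,4-dihydroxyphenyl)nonan-1-one | O=C(CCCCCCCCc1ccc(O)c(O)c1)c1c(O)cccc1O | target

**Step count**
Total: 11 steps. Longest linear sequence: 9 steps (steps 1–5 and 8–11); steps 6 and 7 are a two-step branch to cyclobutenone.

**Steps most likely to fail**

1. Step 8. The ynol ether in 10 is hindered and inductively deactivated by the propargylic silyloxy group, so its addition to vinylketene may be slower than oligomerisation of 13 and 14, acylation of the product phenol by surplus ketene, or retro-ene loss of ethylene from 10. The fallback gives up the construction of ring A and introduces it as a preformed arene. It sets out from aldehyde 6. 1,3-Dimethoxybenzene is lithiated between its two methoxy groups (n-BuLi, THF, 0 °C) to (2,6-dimethoxyphenyl)lithium F1, which is added to 6 to give 1-(2,6-dimethoxyphenyl)-9-(3,4-dimethoxyphenyl)nonan-1-ol F2. Oxidation with Dess–Martin periodinane should give 1-(2,6-dimethoxyphenyl)-9-(3,4-dimethoxyphenyl)nonan-1-one F3, and BBr3 in CH2Cl2 would cleave all four methyl ethers, so the fallback comes back to the route at 21.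

2. Step 7. Cyclobutenone may polymerise while it is liberated, transferred under vacuum or stored, so that too little reaches the benzannulation. The fallback makes the same vinylketene 14 without the four-membered ring; it sets out from alkyne 10 and comes back at 18. But-3-en-2-one is deprotonated with LiN(SiMe3)2 (THF, −78 °C) to lithium buta-1,3-dien-2-olate F4, which is acylated with CF3CO2CH2CF3 to 1,1,1-trifluorohex-5-ene-2,4-dione F5. Detrifluoroacetylative diazo transfer (MsN3, Et3N, H2O, MeCN) should convert this into 1-diazobut-3-en-2-one F6. Irradiating F6 with 10 in CH2Cl2 at rt should trigger a photochemical Wolff rearrangement to 14, which is trapped by 10; warming to 80 °C then carries 15, 16 and 17 through to 18.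

3. Step 10. The carbinol in 19 carries two ortho substituents and may oxidise slowly on MnO2, leaving time for oxidative degradation of the electron-rich free phenol or for ionisation of 19 to an ortho-quinone methide. The fallback caps the phenol before the oxidation; it sets out from 18 and comes back at 21. Methylation of 18 (MeI, K2CO3, acetone) should give tert-butyl{[9-(3,4-dimethoxyphenyl)-1-(2-ethoxy-6-methoxyphenyl)nonyl]oxy}dimethylsilane F7. Bu4NF in THF then releases 9-(3,4-dimethoxyphenyl)-1-(2-ethoxy-6-methoxyphenyl)nonan-1-ol F8, Dess–Martin periodinane oxidises it to 9-(3,4-dimethoxyphenyl)-1-(2-ethoxy-6-methoxyphenyl)nonan-1-one F9, and BBr3 cleaves the three methyl ethers and the ethyl ether to give 21.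

**Further compounds**
F1 | step 8 | (2,6-dimethoxyphenyl)lithium | COc1cccc(OC)c1[Li]
F2 | step 8 | 1-(2,6-dimethoxyphenyl)-9-(3,4-dimethoxyphenyl)nonan-1-ol (racemic) | COc1cccc(OC)c1C(O)CCCCCCCCc1ccc(OC)c(OC)c1
F3 | step 8 | 1-(2,6-dimethoxyphenyl)-9-(3,4-dimethoxyphenyl)nonan-1-one | COc1cccc(OC)c1C(=O)CCCCCCCCc1ccc(OC)c(OC)c1
F4 | step 7 | lithium buta-1,3-dien-2-olate | C=CC(=C)O[Li]
F5 | step 7 | 1,1,1-trifluorohex-5-ene-2,4-dione | C=CC(=O)CC(=O)C(F)(F)F
F6 | step 7 | 1-diazobut-3-en-2-one | C=CC(=O)C=[N+]=[N-]
F7 | step 10 | tert-butyl{[9-(3,4-dimethoxyphenyl)-1-(2-ethoxy-6-methoxyphenyl)nonyl]oxy}dimethylsilane (racemic) | CCOc1cccc(OC)c1C(O[Si](C)(C)C(C)(C)C)CCCCCCCCc1ccc(OC)c(OC)c1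
F8 | step 10 | 9-(3,4-dimethoxyphenyl)-1-(2-ethoxy-6-methoxyphenyl)nonan-1-ol (racemic) | CCOc1cccc(OC)c1C(O)CCCCCCCCc1ccc(OC)c(OC)c1
F9 | step 10 | 9-(3,4-dimethoxyphenyl)-1-(2-ethoxy-6-methoxyphenyl)nonan-1-one | CCOc1cccc(OC)c1C(=O)CCCCCCCCc1ccc(OC)c(OC)c1
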